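**Retrosynthetic overview**

1. Target 18 comes from its tri-O-methyl ether 17 (BBr3). The pyranone ring C of 17 is opened at C4–C4a and O2–C3 to give benzoic acid 13 and the hexanoyl sulfoxonium ylide 15.
2. Acid 13 comes from aryl bromide 11 (Br/Li exchange, CO2). The dimethoxy-pentyl ring B of 11 comes from cyclohexane-1,3-dione 8 by oxidative aromatisation and methylation, and 8 from ester 6 by hydrolysis and decarboxylation.
3. The strategy rests on ring B being a 5-pentylresorcinol ring whose C1' carries the ether oxygen and sits between C2'(OH) and the pentyl-bearing C6'. C1' can therefore enter as the sp3 carbon of aryloxymalonate 3, and 6 is opened at C1'–C6' and C2'–C3' to 3 and (E)-non-3-en-2-one 4.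
4. Malonate 3 comes from 2-bromo-5-methoxyphenol 1 and dimethyl bromomalonate 2, so the crowded ether C–O bond is made by alkylation at sp3 carbon.
5. Ring order: ring A is bought, ring B is closed in step 2 and aromatised in step 4, ring C is closed last in step 7.

Key step: step 2

Remark: the target has no stereocentre. Compounds 5 to 8 are handled as racemic mixtures of diastereomers, because their stereocentres disappear on aromatisation in step 4.

**Route**

Step 1
Reactants: 1 2-bromo-5-methoxyphenol; 2 dimethyl bromomalonate
Product: 3 dimethyl 2-(2-bromo-5-methoxyphenoxy)malonate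
Conditions: K2CO3, acetone, rt to 50 °C
Reagents that add atoms: none
Why: Williamson-type SN2 O-alkylation, in which the potassium phenoxide of 1 displaces bromide at the doubly ester-activated carbon of 2, so the hindered aryl ether bond of the target is made at an sp3 carbon and no stereocentre is formed.

Step 2
Reactants: 3 dimethyl 2-(2-bromo-5-methoxyphenoxy)malonate; 4 (E)-non-3-en-2-one
Product: 6 methyl 1-(2-bromo-5-methoxyphenoxy)-2,4-dioxo-6-pentylcyclohexane-1-carboxylate (racemic mixture of diastereomers), via Michael adduct 5 (not isolated)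
Conditions: NaOMe (1.2 equiv), MeOH, rt then reflux; aq HCl
Reagents that add atoms: none
Why: Methoxide deprotonates 3 and the aryloxymalonate carbanion adds in a Michael fashion to the beta carbon of 4 to give adduct 5 (bond C1'–C6'); equilibration to the terminal methyl-ketone enolate then allows a Claisen (Dieckmann-type) acyl substitution on one malonate ester (bond C2'–C3') with loss of methoxide, and the product is drained from all equilibria as its stabilised 1,3-dione enolate. The closest known reaction is the Michael–Claisen annulation of dialkyl malonates with non-3-en-2-one that delivers the cyclohexane-1,3-dione precursors of olivetol, here run with a malonate that carries an aryloxy substituent. Ring B closes in a 6-(enolexo)-exo-trig mode, the only closure open to 5, since the internal enolate could reach an ester only through a four-membered ring. The two new stereocentres (the quaternary aryloxy carbon and the pentyl-bearing carbon) arise without control as a thermodynamic mixture of racemic diastereomers, which is acceptable because both are erased in steps 3 and 4. The step needs regioselectivity only, and polarity secures it: the nucleophilic aryloxy-bearing carbon can bond only to the electrophilic pentyl-bearing beta carbon and only the methyl ketone can close onto an ester, so the aryloxy group ends up between a carbonyl carbon and the pentyl-bearing carbon.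

Step 3
Reactants: 6 methyl 1-(2-bromo-5-methoxyphenoxy)-2,4-dioxo-6-pentylcyclohexane-1-carboxylate
Product: 8 4-(2-bromo-5-methoxyphenoxy)-5-pentylcyclohexane-1,3-dione (racemic mixture of diastereomers), via beta-keto acid 7 (not isolated)
Conditions: NaOH, H2O/MeOH, reflux; then HCl to pH 1, 70 °C
Reagents that add atoms: none
Why: Saponification followed by beta-keto acid decarboxylation, in which the ring is held as its dione enolate under hydroxide (shielding the neighbouring carbonyl from retro-Claisen cleavage) while the methyl ester is hydrolysed, and acidification with warming expels CO2 from 7 through the usual six-membered transition state; the aryloxy-bearing carbon is reprotonated without control, which is immaterial because it becomes aromatic in step 4.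

Step 4
Reactants: 8 4-(2-bromo-5-methoxyphenoxy)-5-pentylcyclohexane-1,3-dione
Product: 11 1-bromo-2-(2,4-dimethoxy-6-pentylphenoxy)-4-methoxybenzene, via monomethyl ether 9 (not isolated), via monomethyl ether 10 (not isolated)
Conditions: I2 (1.2 equiv), MeOH, reflux; aq Na2S2O3 wash; then MeI, K2CO3, acetone, reflux
Reagents that add atoms: methanol, CO; iodomethane, CI
Why: Iodine-mediated oxidative aromatisation of a cyclohexane-1,3-dione in methanol (acid-catalysed enol ether formation, alpha-iodination, loss of HI and tautomerisation) should give the regioisomeric resorcinol monomethyl ethers 9 and 10, in which both ring stereocentres are gone, and Williamson methylation of the crude mixture converges both on the single dimethyl ether 11.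

Step 5
Reactants: 11 1-bromo-2-(2,4-dimethoxy-6-pentylphenoxy)-4-methoxybenzene
Product: 13 2-(2,4-dimethoxy-6-pentylphenoxy)-4-methoxybenzoic acid, via aryllithium 12 (not isolated)
Conditions: n-BuLi, THF, −78 °C; CO2; aq HCl
Reagents that add atoms: carbon dioxide, O=C=O
Why: Bromine–lithium exchange at −78 °C is faster than any ortho-lithiation next to the methoxy groups, and carboxylation of the resulting aryllithium 12 with CO2 places the future C1 of the isocoumarin on the carbon that bore bromine.

Step 6
Reactants: 14 hexanoyl chloride
Product: 15 1-[dimethyl(oxo)-λ6-sulfanylidene]heptan-2-one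
Conditions: Me3S(O)I (3 equiv), KOtBu (3 equiv), THF, reflux; then 14, 0 °C to rt
Reagents that add atoms: trimethylsulfoxonium iodide, C[S+](C)(C)=O.[I-]
Why: Acylation of dimethylsulfoxonium methylide (the Corey–Chaykovsky reagent) by an acid chloride, with a second equivalent of the methylide deprotonating the acylsulfoxonium salt, is the standard preparation of bench-stable beta-keto sulfoxonium ylides.

Step 7
Reactants: 13 2-(2,4-dimethoxy-6-pentylphenoxy)-4-methoxybenzoic acid; 15 1-[dimethyl(oxo)-λ6-sulfanylidene]heptan-2-one
Product: 17 8-(2,4-dimethoxy-6-pentylphenoxy)-6-methoxy-3-pentyl-1H-isochromen-1-one, via oxoheptyl acid 16 (not isolated)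
Conditions: [RuCl2(p-cymene)]2 (5 mol %), NaOAc (0.5 equiv), CF3CH2OH, 90 °C
Reagents that add atoms: none
Why: Carboxylate-directed C–H activation/annulation of a benzoic acid with a sulfoxonium ylide as carbene precursor, in which cyclometalation at the only free ortho C–H (the other ortho position carries the aryloxy group), carbene formation with loss of DMSO, migratory insertion and protodemetalation should give keto acid 16, which cyclodehydrates through the carboxyl oxygen to the 3-pentylisocoumarin.

Step 8
Reactants: 17 8-(2,4-dimethoxy-6-pentylphenoxy)-6-methoxy-3-pentyl-1H-isochromen-1-one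
Product: 18 8-(2,4-dihydroxy-6-pentylphenoxy)-6-hydroxy-3-pentyl-1H-isochromen-1-one (CNP0213708.0)
Conditions: BBr3 (8 equiv), CH2Cl2, −78 °C to rt; MeOH then H2O
Reagents that add atoms: none
Why: Lewis-acid ether cleavage with BBr3 removes the three O-methyl groups by bromide attack at the methyl carbons, while the diaryl ether (no sp3 carbon on oxygen) and the isocoumarin lactone are expected to survive, as is usual in BBr3 demethylations of methoxyisocoumarins.

**Compound list**

1 | 2-bromo-5-methoxyphenol | COc1ccc(Br)c(O)c1 | starting material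
2 | dimethyl bromomalonate | COC(=O)C(Br)C(=O)OC | starting material
3 | dimethyl 2-(2-bromo-5-methoxyphenoxy)malonate | COC(=O)C(Oc1cc(OC)ccc1Br)C(=O)OC | intermediate
4 | (E)-non-3-en-2-one | CCCCC/C=C/C(C)=O | starting material
5 | dimethyl 2-(2-bromo-5-methoxyphenoxy)-2-(2-oxononan-4-yl)malonate (racemic) | CCCCCC(CC(C)=O)C(Oc1cc(OC)ccc1Br)(C(=O)OC)C(=O)OC | intermediate (not isolated)
6 | methyl 1-(2-bromo-5-methoxyphenoxy)-2,4-dioxo-6-pentylcyclohexane-1-carboxylate (racemic mixture of diastereomers) | CCCCCC1CC(=O)CC(=O)C1(Oc1cc(OC)ccc1Br)C(=O)OC | intermediate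
7 | 1-(2-bromo-5-methoxyphenoxy)-2,4-dioxo-6-pentylcyclohexane-1-carboxylic acid (racemic mixture of diastereomers) | CCCCCC1CC(=O)CC(=O)C1(Oc1cc(OC)ccc1Br)C(=O)O | intermediate (not isolated)
8 | 4-(2-bromo-5-methoxyphenoxy)-5-pentylcyclohexane-1,3-dione (racemic mixture of diastereomers) | CCCCCC1CC(=O)CC(=O)C1Oc1cc(OC)ccc1Br | intermediate
9 | 2-(2-bromo-5-methoxyphenoxy)-5-methoxy-3-pentylphenol | CCCCCc1cc(OC)cc(O)c1Oc1cc(OC)ccc1Br | intermediate (not isolated)
10 | 4-(2-bromo-5-methoxyphenoxy)-3-methoxy-5-pentylphenol | CCCCCc1cc(O)cc(OC)c1Oc1cc(OC)ccc1Br | intermediate (not isolated)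
11 | 1-bromo-2-(2,4-dimethoxy-6-pentylphenoxy)-4-methoxybenzene | CCCCCc1cc(OC)cc(OC)c1Oc1cc(OC)ccc1Br | intermediate
12 | [2-(2,4-dimethoxy-6-pentylphenoxy)-4-methoxyphenyl]lithium | [Li]c1ccc(OC)cc1Oc1c(OC)cc(OC)cc1CCCCC | intermediate (not isolated)
13 | 2-(2,4-dimethoxy-6-pentylphenoxy)-4-methoxybenzoic acid | CCCCCc1cc(OC)cc(OC)c1Oc1cc(OC)ccc1C(=O)O | intermediate
14 | hexanoyl chloride | CCCCCC(Cl)=O | starting material
15 | 1-[dimethyl(oxo)-λ6-sulfanylidene]heptan-2-one | CCCCCC(=O)C=S(C)(C)=O | intermediate
16 | 2-(2,4-dimethoxy-6-pentylphenoxy)-4-methoxy-6-(2-oxoheptyl)benzoic acid | CCCCCC(=O)Cc1cc(OC)cc(Oc2c(OC)cc(OC)cc2CCCCC)c1C(=O)O | intermediate (not isolated)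
17 | 8-(2,4-dimethoxy-6-pentylphenoxy)-6-methoxy-3-pentyl-1H-isochromen-1-one | CCCCCc1cc2cc(OC)cc(Oc3c(OC)cc(OC)cc3CCCCC)c2c(=O)o1 | intermediate
18 | 8-(2,4-dihydroxy-6-pentylphenoxy)-6-hydroxy-3-pentyl-1H-isochromen-1-one | CCCCCc1cc2cc(O)cc(Oc3c(O)cc(O)cc3CCCCC)c2c(=O)o1 | target

**Step count**

Total steps: 8. Longest linear sequence: 7 steps (steps 1, 2, 3, 4, 5, 7 and 8); step 6 is a one-step side branch.

**Steps most likely to fail**

Step 2 (key step). The Michael addition of the fully substituted, hindered aryloxymalonate anion to a beta-alkyl enone is reversible and may lie on the side of the reactants. Retro-Michael cleavage, base-induced self-condensation of the enone, or methoxide-induced loss of a methoxycarbonyl group from the non-enolisable adduct could then outrun ring closure.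

The fallback sets out from 3 and replaces the enone by a doubly activated acceptor, methyl 2-acetyloct-2-enoate F1, made by Knoevenagel condensation of hexanal with methyl acetoacetate (piperidine, AcOH). Addition of 3 to F1 (NaOMe, MeOH) should give trimethyl 1-(2-bromo-5-methoxyphenoxy)-4-oxo-2-pentylpentane-1,1,3-tricarboxylate F2, held as its stabilised acetoacetate enolate, which removes the unfavourable equilibrium. Heating with further NaOMe closes the same ring through the methyl ketone, as in the classical acetoacetate–crotonate route to 5-alkylcyclohexane-1,3-diones, to give dimethyl 1-(2-bromo-5-methoxyphenoxy)-4,6-dioxo-2-pentylcyclohexane-1,3-dicarboxylate F3. Hydroxide hydrolysis gives 1-(2-bromo-5-methoxyphenoxy)-4,6-dioxo-2-pentylcyclohexane-1,3-dicarboxylic acid F4, both carboxyl groups of which are beta to a ring carbonyl and are lost on acidification and warming. The route is rejoined at 8.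

Step 4. Iodination may stall at the carbon between the two carbonyl groups, dehydroiodination may be incomplete, or the material may degrade under the hot acidic conditions, so that aromatisation does not go to completion.

The fallback sets out from 8 and replaces the halogen oxidation by stepwise enolate chemistry. Acid-catalysed etherification (MeOH, TsOH) at the less hindered carbonyl should give 6-(2-bromo-5-methoxyphenoxy)-3-methoxy-5-pentylcyclohex-2-en-1-one F5, purified from any regioisomer. Kinetic deprotonation at the aryloxy-bearing alpha' carbon (LDA, THF, −78 °C) and trapping with PhSeCl should give 6-(2-bromo-5-methoxyphenoxy)-3-methoxy-5-pentyl-6-(phenylselanyl)cyclohex-2-en-1-one F6, with selenium entering anti to the pentyl group. Oxidation with H2O2 gives the selenoxide 6-(2-bromo-5-methoxyphenoxy)-3-methoxy-5-pentyl-6-(phenylseleninyl)cyclohex-2-en-1-one F7, whose syn elimination towards the pentyl-bearing carbon and tautomerisation deliver phenol 9. The route is rejoined at 9, which is methylated to 11 as in the second stage of step 4.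

Step 7. The carbene derived from the ylide may insert into the carboxylic O–H bond (ester formation) instead of the C–H bond, and cyclometalation may be slow because the carboxylate is twisted out of plane by the bulky ortho aryloxy group.

The fallback sets out from 13 and changes the directing group. Carbodiimide coupling with MeONH2·HCl (EDC·HCl, Et3N, CH2Cl2) gives 2-(2,4-dimethoxy-6-pentylphenoxy)-N,4-dimethoxybenzamide F8, which has no acidic O–H and binds the metal through nitrogen. The known C–H acylmethylation of N-methoxybenzamides with sulfoxonium ylides ([Cp*RhCl2]2, AgSbF6, ClCH2CH2Cl, 80 °C, with 15) should then give 2-(2,4-dimethoxy-6-pentylphenoxy)-N,4-dimethoxy-6-(2-oxoheptyl)benzamide F9. Under acid (AcOH, heat) F9 cyclises through the amide carbonyl oxygen with loss of methoxyamine, and the route is rejoined at 17.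

**Further compounds**

F1 | step 2 | methyl 2-acetyloct-2-enoate (E/Z mixture) | CCCCCC=C(C(C)=O)C(=O)OC
F2 | step 2 | trimethyl 1-(2-bromo-5-methoxyphenoxy)-4-oxo-2-pentylpentane-1,1,3-tricarboxylate (racemic mixture of diastereomers) | CCCCCC(C(C(C)=O)C(=O)OC)C(Oc1cc(OC)ccc1Br)(C(=O)OC)C(=O)OC
F3 | step 2 | dimethyl 1-(2-bromo-5-methoxyphenoxy)-4,6-dioxo-2-pentylcyclohexane-1,3-dicarboxylate (racemic mixture of diastereomers) | CCCCCC1C(C(=O)OC)C(=O)CC(=O)C1(Oc1cc(OC)ccc1Br)C(=O)OC
F4 | step 2 | 1-(2-bromo-5-methoxyphenoxy)-4,6-dioxo-2-pentylcyclohexane-1,3-dicarboxylic acid (racemic mixture of diastereomers) | CCCCCC1C(C(=O)O)C(=O)CC(=O)C1(Oc1cc(OC)ccc1Br)C(=O)O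
F5 | step 4 | 6-(2-bromo-5-methoxyphenoxy)-3-methoxy-5-pentylcyclohex-2-en-1-one (racemic mixture of diastereomers) | CCCCCC1CC(OC)=CC(=O)C1Oc1cc(OC)ccc1Br
F6 | step 4 | 6-(2-bromo-5-methoxyphenoxy)-3-methoxy-5-pentyl-6-(phenylselanyl)cyclohex-2-en-1-one (racemic mixture of diastereomers) | CCCCCC1CC(OC)=CC(=O)C1(Oc1cc(OC)ccc1Br)[Se]c1ccccc1
F7 | step 4 | 6-(2-bromo-5-methoxyphenoxy)-3-methoxy-5-pentyl-6-(phenylseleninyl)cyclohex-2-en-1-one (racemic mixture of diastereomers) | CCCCCC1CC(OC)=CC(=O)C1(Oc1cc(OC)ccc1Br)[Se](=O)c1ccccc1
F8 | step 7 | 2-(2,4-dimethoxy-6-pentylphenoxy)-N,4-dimethoxybenzamide | CCCCCc1cc(OC)cc(OC)c1Oc1cc(OC)ccc1C(=O)NOC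
F9 | step 7 | 2-(2,4-dimethoxy-6-pentylphenoxy)-N,4-dimethoxy-6-(2-oxoheptyl)benzamide | CCCCCC(=O)Cc1cc(OC)cc(Oc2c(OC)cc(OC)cc2CCCCC)c1C(=O)NOC
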